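What I want from the elm flask is how much target it holds at 4.0 h and which move after that pays.

| setting | elm | alder | flask |
|---|---|---|---|
| starting material | 0.050 M | 0.050 M | 0.050 M |
| partner | 0.075 M | 0.075 M | 0.0750 M |
| second substrate | 0.25 M | 0.12 M | 0.250 M |
| third substrate | 0.025 M | 0.025 M | 0.0250 M |
| remark | the very flask that is asked about, followed so far | run made earlier |  |
| time |  |  | 4.0 h |

| run | time / min | target / % | starting material / % |
|---|---|---|---|
| elm | 15.0 | 20.0 | 41.1 |
| elm | 40.0 | 19.9 | 26.7 |
| elm | 80.0 | 19.2 | 25.9 |
| elm | 180 | 20.0 | 27.3 |
| alder | 1.33 | 15.3 | 85.2 |
| alder | 2.50 | 18.6 | 79.3 |
| alder | 4.00 | 24.6 | 63.8 |
| alder | 5.00 | 26.3 | 60.1 |

(scatter of a reading: 1 percentage point)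

- south-east: at 4.0 h take out 90% of the target then present, then wait 4.0 h
- west: at 4.0 h add partner, 100% of the amount charged, then wait 4.0 h
- south-west: at 4.0 h add starting material, 50.0% of the amount charged, then wait 4.0 h
- north: change nothing and wait 4.0 h more

- target, in percent of the starting material first charged, at 4.0 h
- what to do for the largest gain in target; "none" if nothing gains more than 2 percentage points (south-east / west / south-west / north / none)
- target present, with what was taken out counted in, in percent of the starting material first charged, after west
- target present, with what was taken out counted in, in percent of the starting material first charged, after north

- target taken out counts as made
- the analysis behind the earlier runs scatters by 1 percentage point, standard deviation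
- additions bring no volume worth counting

The elm readings of target stand flat from 40.0 min on, with a mean of 19.7%, and starting material stands flat beside them at about 0.266 of its charge. I take partner to be the limiting reagent: counted one for one, the converted starting material took 0.489 of the partner charge, and I book the remainder to the second and third substrates as a guess.

Late in elm, target over starting material gone is 0.269, and I carry this on as the standing share, the fraction of the converted starting material that stands as target. The last alder reading offers a second way to it and gives 0.659, so the two part. Alder is the one that cheats, since its share was still falling when the readings ended, from 1.03 at 1.33 min, while elm fell from 0.340 at 15.0 min and then held. In elm, a share that falls and then holds suggests to me that target passes into an unseen form and balances with it.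

So I expect waiting to leave elm at 19.7%, and adding starting material without partner to give no target. If added partner converts the whole charge of starting material, the standing share puts target at 26.9%, a gain of 7.2 percentage points. Taking out 90% of the target lets the remaining pool split again, which gains 13 points, more than west, so I choose south-east.

The forecast gives 19.8%, 20% after west, 19.8% after north and the choice none, on the ground that “the limiting reagent is gone”.

The simulation gives 19.3% and chooses south-east, which gains 13 points, more than the 6.6 points of west; west ends at 25.8% and north at 19.3%. At 240 min the elm flask holds 0% of its partner and 26.7% of its starting material. The standing share, applied to 19.3%, gives south-east 13 points.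

    target ⇌ isomer of the product (K = 2.80, k = 0.00330 /s)
    third substrate + partner → third product (k = 0.00430 /M/s)
    second substrate + partner → second product (k = 0.00320 /M/s)
    starting material + partner → target (k = 0.0290 /M/s)

In the neighbour flask with 0.30 M of partner, or 6.00 equiv, I take the whole charge as converted, so the standing share gives 26.9% of target. The computed neighbour flask holds 26.3% of target at its end, with 0% of its starting material left.

The numbers in the tables are simulated from invented constants, noise included.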